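**Strategy.** Carotenoid numbering is used (ring A = C1–C6; primed atoms = acyclic half). The route rests on the C12′–C13′ sp2–sp2 single bond. The right half is carried as a C24 polyenyne diol ending in a propynyl group (C20′H3–C13′≡C14′). The left half is a C16 (E)-alkenyl iodide at C12′. In one flask Cp2Zr(H)Cl adds syn across C13′≡C14′, placing zirconium on C13′, and Zn/Pd-mediated coupling joins C13′ to C12′. The bond, the E geometry of C13′=C14′ and the complete undecaene arise together. The ring A 3,4-diol is masked only as transient zirconium alkoxides. The step exploits the small methyl C20′ on C13′ opposite the polyenyl chain on C14′.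

Key step: step 9

Assumption 1: pseudoionone is used as the (3E,5E) isomer (technical material holds some 5Z isomer, which is removed by fractional distillation before use).
Assumption 2: the (+)-camphor-derived oxaziridine is taken to deliver oxygen to the enolate face that gives (3R); if a test run shows the opposite sense, its commercial antipode is used in the same step.
Remark: in the SMILES the η5-cyclopentadienyl (Cp) ligands on zirconium are written as σ-bonded rings.

Step 1
Reactants: 1 (3E,5E)-pseudoionone
Product: 2 (2E,4E,6E)-3,7,11-trimethyldodeca-2,4,6,10-tetraenenitrile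
Conditions: (EtO)2P(O)CH2CN, NaH, THF, 0 °C to rt; chromatography
Reagents that add atoms: diethyl cyanomethylphosphonate, CCOP(=O)(CC#N)OCC
Why: Horner–Wadsworth–Emmons olefination of the methyl dienone with the small stabilised cyanomethylphosphonate anion should favour the E geometry at C9′=C10′, and the minor 2Z nitrile is removed by chromatography.

Step 2
Reactants: 2 (2E,4E,6E)-3,7,11-trimethyldodeca-2,4,6,10-tetraenenitrile
Product: 4 (2E,4E,6E)-3,7,11-trimethyldodeca-2,4,6,10-tetraenal, via N-diisobutylaluminio imine 3 (not isolated)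
Conditions: i-Bu2AlH (1.2 equiv), toluene, −78 °C; then wet silica gel, 0 °C
Reagents that add atoms: water, O
Why: Partial reduction of a nitrile: i-Bu2AlH adds once to give an aluminium imine that is stable in the cold and is hydrolysed to the aldehyde on work-up, while the polyene is left untouched.

Step 3
Reactants: 4 (2E,4E,6E)-3,7,11-trimethyldodeca-2,4,6,10-tetraenal
Product: 5 (1E,3E,5E,7E)-1-iodo-4,8,12-trimethyltrideca-1,3,5,7,11-pentaene (C16 iodide)
Conditions: CrCl2 (8 equiv), CHI3 (2 equiv), THF–1,4-dioxane, 0 °C, dark; used promptly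
Reagents that add atoms: iodoform, IC(I)I
Why: Takai olefination: the geminal dichromium species from CHI3 and CrCl2 adds to the aldehyde and eliminates to the (E)-alkenyl iodide, which adds C12′ and sets C11′=C12′ as E.

Step 4
Reactants: 6 1-bromobut-2-yne
Product: 7 diethyl but-2-yn-1-ylphosphonate
Conditions: P(OEt)3, neat, 120 °C
Reagents that add atoms: triethyl phosphite, CCOP(OCC)OCC
Why: Michaelis–Arbuzov reaction of an unhindered primary propargylic bromide should proceed by direct displacement followed by loss of bromoethane.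

Step 5
Reactants: 7 diethyl but-2-yn-1-ylphosphonate; 8 all-trans-retinal
Product: 10 1,3,3-trimethyl-2-[(1E,3E,5E,7E,9E)-3,7-dimethyltrideca-1,3,5,7,9-pentaen-11-yn-1-yl]cyclohex-1-ene (C24 polyenyne), via lithiated phosphonate 9 (not isolated)
Conditions: LiN(SiMe3)2, THF, −78 °C; then 8, −78 to 0 °C, dark
Reagents that add atoms: none
Why: Horner–Wadsworth–Emmons olefination of the polyenal with the propargylic phosphonate anion should give the E enyne at C15=C15′ and installs the propynyl terminus C14′≡C13′–C20′ in one operation.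

Step 6
Reactants: 10 C24 polyenyne
Product: 11 2,4,4-trimethyl-3-[(1E,3E,5E,7E,9E)-3,7-dimethyltrideca-1,3,5,7,9-pentaen-11-yn-1-yl]cyclohex-2-en-1-one (4-oxo polyenyne)
Conditions: NaClO3 (2 equiv), NaI (5 mol %), dilute H2SO4 (pH 3), CH2Cl2–H2O, 20 °C, dark
Reagents that add atoms: sodium chlorate, [Na+].[O-]Cl(=O)=O
Why: Iodine-mediated halate oxidation is the reaction type known to turn the ring C4 methylene of β-end-group polyenes into the 4-ketone; it should act only at C4 of ring A, the sole CH2 allylic to the polyene terminus, and the iodine present should also equilibrate any 15Z isomer to all-E.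

Step 7
Reactants: 11 4-oxo polyenyne
Product: 13 (6R)-6-hydroxy-2,4,4-trimethyl-3-[(1E,3E,5E,7E,9E)-3,7-dimethyltrideca-1,3,5,7,9-pentaen-11-yn-1-yl]cyclohex-2-en-1-one [(3R)-3-hydroxy-4-oxo polyenyne], via sodium enolate 12 (not isolated)
Conditions: NaN(SiMe3)2 (1.1 equiv), THF, −78 °C; (+)-(camphorsulfonyl)oxaziridine (1.3 equiv), −78 °C; AcOH quench; argon, dark
Reagents that add atoms: (+)-(2R,8aS)-(camphorsulfonyl)oxaziridine, CC1(C)[C@@H]2CC[C@]13CS(=O)(=O)N4O[C@@]34C2
Why: Davis asymmetric enolate hydroxylation: kinetic deprotonation can occur only at the C3 methylene next to the ketone, and oxygen transfer from the chiral oxaziridine, whose camphor skeleton shields one enolate face, sets C3 as R; enolate oxidation of this kind is known for 4-oxo-β-end-group carotenoids.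

Step 8
Reactants: 13 (3R)-3-hydroxy-4-oxo polyenyne
Product: 15 (1R,2R)-3,5,5-trimethyl-4-[(1E,3E,5E,7E,9E)-3,7-dimethyltrideca-1,3,5,7,9-pentaen-11-yn-1-yl]cyclohex-3-ene-1,2-diol [(3R,4R)-diol polyenyne], via alkoxydiacetoxyborohydride 14 (not isolated)
Conditions: Me4NBH(OAc)3 (4 equiv), MeCN–THF–AcOH, −30 °C, dark
Reagents that add atoms: none
Why: Hydroxy-directed Saksena–Evans reduction: O3 replaces one acetate on boron and the hydride is delivered within the complex to C4 from the face that carries O3, which is also the axial trajectory of the half-chair, so the new 4-OH is trans to the 3-OH and C4 becomes R.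

Step 9
Reactants: 15 (3R,4R)-diol polyenyne; 5 C16 iodide
Product: 19 (all-E,3R,4R)-β,ψ-carotene-3,4-diol (target), via trizirconated alkenylzirconocene 16 (not isolated), via alkenylzinc chloride 17 (not isolated), via coupled bis-zirconium alkoxide 18 (not isolated)
Conditions: Cp2Zr(H)Cl (3.3 equiv), THF, 0 °C to rt, dark; ZnCl2 (1.1 equiv), 0 °C; 5 (1.2 equiv), Pd(PPh3)4 (5 mol %), rt; then aq. NaHCO3
Reagents that add atoms: none
Why: Cp2Zr(H)Cl first turns both O–H groups into chlorozirconocene alkoxides with loss of H2 and then adds H–Zr syn across C13′≡C14′ to give 16; ZnCl2 moves C13′ to zinc (17), zerovalent palladium inserts into the C12′–I bond of 5, and transmetalation followed by reductive elimination forms C12′–C13′ with retention at both alkenyl carbons. The closest known reaction type is the hydrozirconation/ZnCl2/Pd(PPh3)4 Negishi coupling of methyl-capped internal alkynes with (E)-alkenyl iodides, which gives (E,E)-dienes bearing the methyl group on the coupled carbon. No ring is closed and no stereocentre is created; the new stereo-element is C13′=C14′, whose E geometry follows from the syn addition, while C11′=C12′ keeps the E geometry set in step 3. The step needs regioselectivity (zirconium on C13′, hydrogen on C14′), secured by the small methyl C20′ against the polyenyl chain and by the slight excess of Cp2Zr(H)Cl, which equilibrates the regioisomers to the less crowded one; it also needs chemoselectivity for the alkyne, secured because the di- and trisubstituted alkenes of both polyenes hydrozirconate far more slowly. C3 and C4 of ring A are not touched, since only their O–H bonds react and the O–Zr bonds of 18 are hydrolysed on work-up.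

**Compound list**
1 | (3E,5E)-6,10-dimethylundeca-3,5,9-trien-2-one (pseudoionone) | CC(C)=CCC/C(C)=C/C=C/C(C)=O | starting material
2 | (2E,4E,6E)-3,7,11-trimethyldodeca-2,4,6,10-tetraenenitrile | CC(C)=CCC/C(C)=C/C=C/C(C)=C/C#N | intermediate
3 | N-(diisobutylaluminio) imine of aldehyde 4 (not isolated) | CC(C)=CCC/C(C)=C/C=C/C(C)=C/C=N[Al](CC(C)C)CC(C)C | intermediate
4 | (2E,4E,6E)-3,7,11-trimethyldodeca-2,4,6,10-tetraenal | CC(C)=CCC/C(C)=C/C=C/C(C)=C/C=O | intermediate
5 | (1E,3E,5E,7E)-1-iodo-4,8,12-trimethyltrideca-1,3,5,7,11-pentaene (C1′–C12′, iodine on C12′) | CC(C)=CCC/C(C)=C/C=C/C(C)=C/C=C/I | intermediate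
6 | 1-bromobut-2-yne | CC#CCBr | starting material
7 | diethyl but-2-yn-1-ylphosphonate | CC#CCP(=O)(OCC)OCC | intermediate
8 | all-trans-retinal | O=C/C=C(C)/C=C/C=C(C)/C=C/C1=C(C)CCCC1(C)C | starting material
9 | lithium salt of the α-carbanion of 7 (not isolated) | [Li+].CC#C[CH-]P(=O)(OCC)OCC | intermediate
10 | C24 polyenyne: 1,3,3-trimethyl-2-[(1E,3E,5E,7E,9E)-3,7-dimethyltrideca-1,3,5,7,9-pentaen-11-yn-1-yl]cyclohex-1-ene | CC#C/C=C/C=C(C)/C=C/C=C(C)/C=C/C1=C(C)CCCC1(C)C | intermediate
11 | 4-oxo polyenyne: 2,4,4-trimethyl-3-[(1E,3E,5E,7E,9E)-3,7-dimethyltrideca-1,3,5,7,9-pentaen-11-yn-1-yl]cyclohex-2-en-1-one | CC#C/C=C/C=C(C)/C=C/C=C(C)/C=C/C1=C(C)C(=O)CCC1(C)C | intermediate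
12 | sodium C3=C4 enolate of 11 (not isolated) | [Na+].CC#C/C=C/C=C(C)/C=C/C=C(C)/C=C/C1=C(C)C([O-])=CCC1(C)C | intermediate
13 | (3R)-3-hydroxy-4-oxo polyenyne: (6R)-6-hydroxy derivative of 11 | CC#C/C=C/C=C(C)/C=C/C=C(C)/C=C/C1=C(C)C(=O)[C@H](O)CC1(C)C | intermediate
14 | tetramethylammonium salt of 13 bound through O3 to BH(OAc)2 (not isolated) | C[N+](C)(C)C.CC#C/C=C/C=C(C)/C=C/C=C(C)/C=C/C1=C(C)C(=O)[C@H](O[BH-](OC(C)=O)OC(C)=O)CC1(C)C | intermediate
15 | (3R,4R)-diol polyenyne: (1R,2R)-3,5,5-trimethyl-4-[(1E,3E,5E,7E,9E)-3,7-dimethyltrideca-1,3,5,7,9-pentaen-11-yn-1-yl]cyclohex-3-ene-1,2-diol (trans-diol) | CC#C/C=C/C=C(C)/C=C/C=C(C)/C=C/C1=C(C)[C@@H](O)[C@H](O)CC1(C)C | intermediate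
16 | 15 after syn H–Zr addition: ZrCp2Cl on C13′ (anti to C15′), H on C14′, O3 and O4 as O–ZrCp2Cl (not isolated) | Cl[Zr](C1C=CC=C1)(C1C=CC=C1)/C(C)=C/C=C/C=C(C)/C=C/C=C(C)/C=C/C1=C(C)[C@@H](O[Zr](Cl)(C2C=CC=C2)C2C=CC=C2)[C@H](O[Zr](Cl)(C2C=CC=C2)C2C=CC=C2)CC1(C)C | intermediate
17 | as 16 but ZnCl on C13′ (not isolated) | Cl[Zn]/C(C)=C/C=C/C=C(C)/C=C/C=C(C)/C=C/C1=C(C)[C@@H](O[Zr](Cl)(C2C=CC=C2)C2C=CC=C2)[C@H](O[Zr](Cl)(C2C=CC=C2)C2C=CC=C2)CC1(C)C | intermediate
18 | 19 with O3 and O4 as O–ZrCp2Cl (not isolated) | CC(C)=CCC/C(C)=C/C=C/C(C)=C/C=C/C(C)=C/C=C/C=C(C)/C=C/C=C(C)/C=C/C1=C(C)[C@@H](O[Zr](Cl)(C2C=CC=C2)C2C=CC=C2)[C@H](O[Zr](Cl)(C2C=CC=C2)C2C=CC=C2)CC1(C)C | intermediate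
19 | (all-E,3R,4R)-β,ψ-carotene-3,4-diol | CC(C)=CCC/C(C)=C/C=C/C(C)=C/C=C/C(C)=C/C=C/C=C(C)/C=C/C=C(C)/C=C/C1=C(C)[C@@H](O)[C@H](O)CC1(C)C | target

**Total step count:** 9.
**Longest linear sequence:** 6 steps (4, 5, 6, 7, 8, 9, from 1-bromobut-2-yne); 5 steps from retinal; 4 steps from pseudoionone.

**Steps most likely to fail**

1. Step 9. Zirconium may add with poor regioselectivity across C13′≡C14′. The alkenylmetal may also be lost by protonolysis or by slow transmetalation next to the bulky zirconium alkoxides. The fallback sets out from 15. Copper-catalysed protoboration (B2pin2, CuCl, Xantphos, NaOtBu, MeOH, THF, rt) tolerates the free diol. It is steered electronically: copper goes to C14′ next to the polyene and boron to C13′. It should give the C13′ pinacol boronate F1, with boron anti to C15′, which can be freed from any regioisomer before the coupling. Suzuki–Miyaura coupling of F1 with 5 (Pd(dppf)Cl2, K3PO4, THF–H2O, rt, dark) forms the same C12′–C13′ bond and comes back to the route at 19.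

2. Step 7. Oxygen transfer to the flat cross-conjugated enolate may show poor facial selectivity, or the product may be oxidised further. The fallback sets out from 11. Aerobic oxidation of the potassium enolate (KOtBu, O2, THF–t-BuOH, −30 °C) should give the diosphenol F2. Asymmetric transfer hydrogenation of its 3-keto tautomer (RuCl(p-cymene)[(R,R)-TsDPEN], HCO2H–Et3N, CH2Cl2, 0 °C) is catalyst controlled, with the C4 acyl carbon taking the place of the π substituent. Stopped at the ketol stage, it should give (3R) and comes back to the route at 13.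

3. Step 8. Intermolecular hydride delivery may compete and erode the facial selectivity, which would give the cis-diol. The acidic medium may also ionise the allylic C4–O bond. The fallback sets out from 13 and replaces substrate direction by catalyst control. Asymmetric transfer hydrogenation with RuCl(p-cymene)[(S,S)-TsDPEN] (HCO2H–Et3N, CH2Cl2, 0 °C, short contact to avoid epimerisation at C3) should deliver hydride to the face that gives (4R), with the C5=C6 alkene acting as the π substituent. It comes back to the route at 15; no new compound is made (F0).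

**Further compounds**
F1 | step 9 | C13′ pinacol boronate of 15 (Bpin on C13′ anti to C15′, H on C14′, free 3R,4R-diol) | CC1(C)OB(OC1(C)C)/C(C)=C/C=C/C=C(C)/C=C/C=C(C)/C=C/C1=C(C)[C@@H](O)[C@H](O)CC1(C)C
F2 | step 7 | diosphenol: 2-hydroxy-4,4,6-trimethyl-5-[(1E,3E,5E,7E,9E)-3,7-dimethyltrideca-1,3,5,7,9-pentaen-11-yn-1-yl]cyclohexa-2,5-dien-1-one | CC#C/C=C/C=C(C)/C=C/C=C(C)/C=C/C1=C(C)C(=O)C(O)=CC1(C)C
F0 | step 8 | none | none
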